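**Retrosynthetic overview**

1. Piscerythrinetin comes from its 5,7-di-O-allyl ether; the allyl groups are taken off last with zerovalent palladium, which leaves the aryl methyl ethers and the C-5' prenyl group.
2. Ring C is closed last and at carbon: the C-4 to C-4a disconnection (intramolecular Friedel-Crafts acylation) leads to (Z)-3-[3,5-bis(allyloxy)phenoxy]-2-arylacrylic acid, in which O-1 already joins ring A to C-2.
3. The O-1 to C-2 bond comes from addition-elimination of 3,5-bis(allyloxy)phenol (ring A, from phloroglucinol) on the Z enol tosylate of the α-formyl arylacetate (ring B, from homovanillic acid by ortho-Claisen allyl transfer, O-methylation, cross-metathesis to prenyl and formylation).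
4. Structural feature used: C-4a is ortho to O-1 (on C-8a) and to O-5 and para to O-7, and the two carbons ortho to the ether oxygen of a 3,5-dioxygenated aryl ether are identical, so acylation at carbon can give only one chromone.
5. Ring order: rings A and B are bought as arenes; ring C (the pyranone) is the only ring made.

Key step: step 11

Remark on geometry: only the Z isomer of the aryloxyacrylate, its acid and its acid chloride (aryloxy cis to the carboxyl carbon) can close directly. Any E isomer is carried on unseparated, on the assumption that rotation about C-2 to C-3 in the SnCl4-bound acyl species (oxocarbenium/ketene resonance form) feeds it into the same closure.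

**Route**

Step 1
Reactants: 1 phloroglucinol; 2 allyl bromide
Product: 3 3,5-bis(allyloxy)phenol
Conditions: allyl bromide (2 equiv), K2CO3, DMF, 0 °C to rt; chromatography
Reagents that add atoms: allyl bromide, C=CCBr
Why: Williamson etherification with two equivalents of halide should give the di-O-allyl ether as the main component of a separable mono-, di- and tri-ether mixture, oxygen alkylation of the phloroglucinol anion being favoured in a dipolar aprotic solvent.

Step 2
Reactants: 4 homovanillic acid
Product: 5 methyl 2-(4-hydroxy-3-methoxyphenyl)acetate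
Conditions: MeOH, H2SO4 (cat.), reflux
Reagents that add atoms: methanol, CO
Why: Fischer esterification of the arylacetic acid in excess methanol, which leaves the phenol untouched.

Step 3
Reactants: 5 methyl 2-(4-hydroxy-3-methoxyphenyl)acetate; 2 allyl bromide
Product: 6 methyl 2-(4-allyloxy-3-methoxyphenyl)acetate
Conditions: allyl bromide, K2CO3, acetone, reflux
Reagents that add atoms: allyl bromide, C=CCBr
Why: Williamson etherification of the only phenol, K2CO3 being too weak a base to alkylate the ester α-carbon.

Step 4
Reactants: 6 methyl 2-(4-allyloxy-3-methoxyphenyl)acetate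
Product: 7 methyl 2-(3-allyl-4-hydroxy-5-methoxyphenyl)acetate
Conditions: N,N-diethylaniline, 195 °C
Reagents that add atoms: none
Why: Aromatic Claisen rearrangement, in which the [3,3] shift delivers the allyl group to C-5, the only unsubstituted ortho carbon, and tautomerisation returns the phenol.

Step 5
Reactants: 7 methyl 2-(3-allyl-4-hydroxy-5-methoxyphenyl)acetate
Product: 8 methyl 2-(3-allyl-4,5-dimethoxyphenyl)acetate
Conditions: MeI, K2CO3, acetone, reflux
Reagents that add atoms: iodomethane, CI
Why: Williamson O-methylation of the phenol, which fixes the 3,4-dimethoxy pattern of ring B.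

Step 6
Reactants: 8 methyl 2-(3-allyl-4,5-dimethoxyphenyl)acetate
Product: 9 methyl 2-[3,4-dimethoxy-5-(3-methylbut-2-enyl)phenyl]acetate
Conditions: 2-methyl-2-butene (excess), second-generation Grubbs catalyst RuCl2(=CHPh)(PCy3)(1,3-dimesitylimidazolidin-2-ylidene) (cat.), CH2Cl2, 40 °C
Reagents that add atoms: 2-methyl-2-butene, CC=C(C)C
Why: Olefin cross-metathesis of a terminal alkene with excess 2-methyl-2-butene is a standard way to turn an aryl allyl group into a prenyl group, with propene leaving as a gas.

Step 7
Reactants: 9 methyl 2-[3,4-dimethoxy-5-(3-methylbut-2-enyl)phenyl]acetate; 10 methyl formate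
Product: 11 methyl (Z)-2-[3,4-dimethoxy-5-(3-methylbut-2-enyl)phenyl]-3-hydroxyacrylate (enol tautomer of the α-formyl ester)
Conditions: NaH, HCO2Me, THF, 0 °C to rt; then cold 1 M HCl
Reagents that add atoms: methyl formate, COC=O
Why: Crossed Claisen condensation, in which the ester enolate is formylated by the non-enolisable methyl formate and the product is drained off as its sodium enolate, which on acidification should give the hydrogen-bonded Z enol.

Step 8
Reactants: 11 methyl (Z)-2-[3,4-dimethoxy-5-(3-methylbut-2-enyl)phenyl]-3-hydroxyacrylate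
Product: 12 methyl (Z)-2-[3,4-dimethoxy-5-(3-methylbut-2-enyl)phenyl]-3-(p-tolylsulfonyloxy)acrylate
Conditions: TsCl, TMEDA, LiCl, MeCN, 0 °C
Reagents that add atoms: p-toluenesulfonyl chloride, Cc1ccc(cc1)S(Cl)(=O)=O
Why: Stereoselective enol tosylation, in which lithium bridges the enolate oxygen and the ester carbonyl so that the oxygen is held cis to CO2Me and sulfonylation should give the Z enol tosylate.

Step 9
Reactants: 12 methyl (Z)-2-[3,4-dimethoxy-5-(3-methylbut-2-enyl)phenyl]-3-(p-tolylsulfonyloxy)acrylate; 3 3,5-bis(allyloxy)phenol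
Product: 13 methyl (Z)-3-[3,5-bis(allyloxy)phenoxy]-2-[3,4-dimethoxy-5-(3-methylbut-2-enyl)phenyl]acrylate
Conditions: K2CO3, DMF, 0 °C to rt
Reagents that add atoms: none
Why: Nucleophilic vinylic substitution by addition-elimination, in which the potassium phenoxide should add through oxygen to C-3 of the β-sulfonyloxy acrylate and tosylate should leave from the short-lived ester enolate before further rotation about C-2 to C-3, so that the Z geometry is retained in the main.

Step 10
Reactants: 13 methyl (Z)-3-[3,5-bis(allyloxy)phenoxy]-2-[3,4-dimethoxy-5-(3-methylbut-2-enyl)phenyl]acrylate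
Product: 14 (Z)-3-[3,5-bis(allyloxy)phenoxy]-2-[3,4-dimethoxy-5-(3-methylbut-2-enyl)phenyl]acrylic acid
Conditions: LiOH, THF/H2O, 0 °C to rt; then 1 M HCl to pH 3, 0 °C
Reagents that add atoms: lithium hydroxide, [Li+].[OH-]
Why: Saponification of the methyl ester without alcohol cosolvent (no alkoxide to exchange the aryloxy group at C-3), the aryloxy donor deactivating C-3 towards hydroxide, so that cold acidification should give the acid with the Z geometry unchanged.

Step 11
Reactants: 14 (Z)-3-[3,5-bis(allyloxy)phenoxy]-2-[3,4-dimethoxy-5-(3-methylbut-2-enyl)phenyl]acrylic acid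
Product: 16 5,7-bis(allyloxy)-3-[3,4-dimethoxy-5-(3-methylbut-2-enyl)phenyl]chromen-4-one, via acid chloride 15 (not isolated)
Conditions: 1-chloro-N,N,2-trimethylpropenylamine, CH2Cl2, 0 °C; then 2,6-di-tert-butyl-4-methylpyridine, SnCl4, CH2Cl2 (0.02 M), −78 to −20 °C
Reagents that add atoms: none
Why: The chloroenamine turns the acid into acid chloride 15 without releasing HCl, and SnCl4 then polarises it to an acylium-type electrophile that is attacked by the ring A carbon ortho to the ether oxygen; loss of the proton to the hindered pyridine restores ring A and leaves the C-4 to C-4a bond and ring C. This is an intramolecular Friedel-Crafts acylation of a 3-aryloxyacrylic acid, the known carbon-closure route to chromones. Ring C closes in the 6-exo-trig mode at the acyl carbon (the C=O ends outside the new ring), and the Z alkene holds the acyl group next to ring A. No stereocenter is formed. Site selectivity needs no control, since the two ortho carbons are related by the symmetry of the 3,5-bis(allyloxy)phenoxy ring and the carbon between the allyloxy groups cannot reach the acyl carbon. Chemoselectivity over the prenyl and allyl alkenes rests on the six-membered intramolecular attack by a carbon that is ortho and para to two allyloxy groups, helped by high dilution, low temperature and a buffer that keeps HCl from adding to the trisubstituted alkene.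

Step 12
Reactants: 16 5,7-bis(allyloxy)-3-[3,4-dimethoxy-5-(3-methylbut-2-enyl)phenyl]chromen-4-one
Product: 17 piscerythrinetin, 5,7-dihydroxy-3-[3,4-dimethoxy-5-(3-methylbut-2-enyl)phenyl]chromen-4-one
Conditions: Pd(PPh3)4 (cat.), morpholine (3 equiv), THF, rt
Reagents that add atoms: none
Why: Tsuji-Trost-type deallylation, in which zerovalent palladium ionises each aryl allyl ether to a π-allyl complex that morpholine captures, while the aryl methyl ethers and the carbon-bound prenyl group offer no leaving group.

**Compound list**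

1 | phloroglucinol (benzene-1,3,5-triol) | Oc1cc(O)cc(O)c1 | starting material
2 | allyl bromide | C=CCBr | starting material
3 | 3,5-bis(allyloxy)phenol | Oc1cc(OCC=C)cc(OCC=C)c1 | intermediate
4 | homovanillic acid | COc1cc(CC(=O)O)ccc1O | starting material
5 | methyl 2-(4-hydroxy-3-methoxyphenyl)acetate | COC(=O)Cc1ccc(O)c(OC)c1 | intermediate
6 | methyl 2-(4-allyloxy-3-methoxyphenyl)acetate | COC(=O)Cc1ccc(OCC=C)c(OC)c1 | intermediate
7 | methyl 2-(3-allyl-4-hydroxy-5-methoxyphenyl)acetate | COC(=O)Cc1cc(CC=C)c(O)c(OC)c1 | intermediate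
8 | methyl 2-(3-allyl-4,5-dimethoxyphenyl)acetate | COC(=O)Cc1cc(CC=C)c(OC)c(OC)c1 | intermediate
9 | methyl 2-[3,4-dimethoxy-5-(3-methylbut-2-enyl)phenyl]acetate | COC(=O)Cc1cc(CC=C(C)C)c(OC)c(OC)c1 | intermediate
10 | methyl formate | COC=O | starting material
11 | methyl (Z)-2-[3,4-dimethoxy-5-(3-methylbut-2-enyl)phenyl]-3-hydroxyacrylate | COC(=O)/C(=C\O)c1cc(OC)c(OC)c(CC=C(C)C)c1 | intermediate
12 | methyl (Z)-2-[3,4-dimethoxy-5-(3-methylbut-2-enyl)phenyl]-3-(p-tolylsulfonyloxy)acrylate | COC(=O)/C(=C\OS(=O)(=O)c1ccc(C)cc1)c1cc(OC)c(OC)c(CC=C(C)C)c1 | intermediate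
13 | methyl (Z)-3-[3,5-bis(allyloxy)phenoxy]-2-[3,4-dimethoxy-5-(3-methylbut-2-enyl)phenyl]acrylate | COC(=O)/C(=C\Oc1cc(OCC=C)cc(OCC=C)c1)c1cc(OC)c(OC)c(CC=C(C)C)c1 | intermediate
14 | (Z)-3-[3,5-bis(allyloxy)phenoxy]-2-[3,4-dimethoxy-5-(3-methylbut-2-enyl)phenyl]acrylic acid | OC(=O)/C(=C\Oc1cc(OCC=C)cc(OCC=C)c1)c1cc(OC)c(OC)c(CC=C(C)C)c1 | intermediate
15 | (Z)-3-[3,5-bis(allyloxy)phenoxy]-2-[3,4-dimethoxy-5-(3-methylbut-2-enyl)phenyl]acryloyl chloride | ClC(=O)/C(=C\Oc1cc(OCC=C)cc(OCC=C)c1)c1cc(OC)c(OC)c(CC=C(C)C)c1 | intermediate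
16 | 5,7-bis(allyloxy)-3-[3,4-dimethoxy-5-(3-methylbut-2-enyl)phenyl]chromen-4-one | C=CCOc1cc(OCC=C)c2c(c1)occ(-c1cc(OC)c(OC)c(CC=C(C)C)c1)c2=O | intermediate
17 | piscerythrinetin | COc1cc(-c2coc3cc(O)cc(O)c3c2=O)cc(CC=C(C)C)c1OC | target

**Step count**

Total: 12 steps. Longest linear sequence: 11 steps (homovanillic acid 4 to 17, steps 2 to 12); step 1 is the convergent branch.

**Steps most likely to fail**

Step 11 (ring closure). The activated acyl species may acylate the trisubstituted prenyl alkene of a second molecule, HCl may add to that alkene, or the Lewis acid may induce a [3,3] shift of an O-allyl group to carbon. Chelation-assisted loss of the 5-O-allyl group would be harmless, since step 12 removes it anyway. The fallback keeps the prenyl group latent as a C-allyl group through the closure; it sets out from 8 and comes back at 17.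
- 8 is formylated as in step 7 to methyl (Z)-2-(3-allyl-4,5-dimethoxyphenyl)-3-hydroxyacrylate F1.
- F1 is tosylated as in step 8 to methyl (Z)-2-(3-allyl-4,5-dimethoxyphenyl)-3-(p-tolylsulfonyloxy)acrylate F2.
- F2 is joined with 3 as in step 9 to methyl (Z)-2-(3-allyl-4,5-dimethoxyphenyl)-3-[3,5-bis(allyloxy)phenoxy]acrylate F3.
- F3 is saponified as in step 10 to (Z)-2-(3-allyl-4,5-dimethoxyphenyl)-3-[3,5-bis(allyloxy)phenoxy]acrylic acid F4.
- F4 is converted with the chloroenamine to (Z)-2-(3-allyl-4,5-dimethoxyphenyl)-3-[3,5-bis(allyloxy)phenoxy]acryloyl chloride F5 and closed with SnCl4 to 3-(3-allyl-4,5-dimethoxyphenyl)-5,7-bis(allyloxy)chromen-4-one F6. Only monosubstituted alkenes, which are far less nucleophilic and less basic than prenyl, are present at this stage.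
- Pd(PPh3)4 and morpholine remove the two O-allyl groups, leaving the C-allyl group, to give 3-(3-allyl-4,5-dimethoxyphenyl)-5,7-dihydroxychromen-4-one F7.
- Cross-metathesis of F7 with excess 2-methyl-2-butene and second-generation Grubbs catalyst should give 17.

Step 9 (aryl enol ether formation). The phenoxide may attack the sulfonyl sulfur instead of C-3 (tosyl transfer to the phenol and return of the enolate of 11), may react through ring carbon, or the alkene geometry may be lost through a longer-lived enolate. The fallback removes the sulfur electrophile; it sets out from 11 and comes back at 13. The enol 11 is converted under Appel-type conditions (PPh3, CBr4, CH2Cl2, 0 °C) into methyl (Z)-3-bromo-2-[3,4-dimethoxy-5-(3-methylbut-2-enyl)phenyl]acrylate F8. F8 should undergo the same addition-elimination with 3 (K2CO3, DMF) to give 13, with bromide as the only leaving group. An E-rich product would have to rely on the equilibration noted in the remark.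

Step 1 (diallylation). Statistical over- and under-alkylation and ring C-allylation of the ambident phloroglucinol anion may leave little of the di-ether. The fallback avoids phloroglucinol; it sets out from 2 and comes back at 3. Bought 5-bromobenzene-1,3-diol F9 is allylated on both oxygens with 2 (K2CO3, acetone) to 1,3-bis(allyloxy)-5-bromobenzene F10. Bromine-lithium exchange (n-BuLi, THF, −78 °C) gives [3,5-bis(allyloxy)phenyl]lithium F11, which is trapped with B(OMe)3 as dimethyl [3,5-bis(allyloxy)phenyl]boronate F12. Oxidation in the same flask with H2O2/NaOH should give 3.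

**Further compounds**

F1 | step 11 | methyl (Z)-2-(3-allyl-4,5-dimethoxyphenyl)-3-hydroxyacrylate | COC(=O)/C(=C\O)c1cc(OC)c(OC)c(CC=C)c1
F2 | step 11 | methyl (Z)-2-(3-allyl-4,5-dimethoxyphenyl)-3-(p-tolylsulfonyloxy)acrylate | COC(=O)/C(=C\OS(=O)(=O)c1ccc(C)cc1)c1cc(OC)c(OC)c(CC=C)c1
F3 | step 11 | methyl (Z)-2-(3-allyl-4,5-dimethoxyphenyl)-3-[3,5-bis(allyloxy)phenoxy]acrylate | COC(=O)/C(=C\Oc1cc(OCC=C)cc(OCC=C)c1)c1cc(OC)c(OC)c(CC=C)c1
F4 | step 11 | (Z)-2-(3-allyl-4,5-dimethoxyphenyl)-3-[3,5-bis(allyloxy)phenoxy]acrylic acid | OC(=O)/C(=C\Oc1cc(OCC=C)cc(OCC=C)c1)c1cc(OC)c(OC)c(CC=C)c1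
F5 | step 11 | (Z)-2-(3-allyl-4,5-dimethoxyphenyl)-3-[3,5-bis(allyloxy)phenoxy]acryloyl chloride | ClC(=O)/C(=C\Oc1cc(OCC=C)cc(OCC=C)c1)c1cc(OC)c(OC)c(CC=C)c1
F6 | step 11 | 3-(3-allyl-4,5-dimethoxyphenyl)-5,7-bis(allyloxy)chromen-4-one | C=CCOc1cc(OCC=C)c2c(c1)occ(-c1cc(OC)c(OC)c(CC=C)c1)c2=O
F7 | step 11 | 3-(3-allyl-4,5-dimethoxyphenyl)-5,7-dihydroxychromen-4-one | C=CCc1cc(cc(OC)c1OC)-c1coc2cc(O)cc(O)c2c1=O
F8 | step 9 | methyl (Z)-3-bromo-2-[3,4-dimethoxy-5-(3-methylbut-2-enyl)phenyl]acrylate | COC(=O)/C(=C\Br)c1cc(OC)c(OC)c(CC=C(C)C)c1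
F9 | step 1 | 5-bromobenzene-1,3-diol | Oc1cc(O)cc(Br)c1
F10 | step 1 | 1,3-bis(allyloxy)-5-bromobenzene | C=CCOc1cc(Br)cc(OCC=C)c1
F11 | step 1 | [3,5-bis(allyloxy)phenyl]lithium | [Li]c1cc(OCC=C)cc(OCC=C)c1
F12 | step 1 | dimethyl [3,5-bis(allyloxy)phenyl]boronate | COB(OC)c1cc(OCC=C)cc(OCC=C)c1
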